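**Assumption:** paraformaldehyde is used as the source of formaldehyde and vinyl bromide as a THF solution; TBSCl, B2pin2, the perester, catalysts and ligands are purchased reagents. The target is the (2S)-flavanone.

## Retrosynthetic overview

1. Target 13 ⇐ tris-TBS ether 12 by a final buffered desilylation.
2. Pyranone ring of 12 ⇐ salicylaldehyde 5 + vinylchromene 11 in one radical annulation: acyl-radical addition makes C3–C4, then Cu-mediated C–O coupling makes O1–C2 and sets 2S.
3. 11 ⇐ silyl chromene 9 by sterically controlled C6–H borylation/vinylation; 9 ⇐ catechol + 3-chloro-3-methylbut-1-yne (propargyl ether Claisen/oxa-6π).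
4. 5 ⇐ resorcinol by silylation, meta C–H borylation/oxidation (third oxygen) and ortho-formylation.
5. Ring order: both benzene rings are bought; the chromene pyran ring is formed first (step 4), the pyranone ring last (step 7).

## Route

**Step 1**
Reactants: 1 resorcinol
Product: 2 1,3-bis(tert-butyldimethylsilyloxy)benzene
Conditions: TBSCl (2.2 equiv), imidazole, DMF, rt
Reagents that add atoms: TBSCl, CC(C)(C)[Si](C)(C)Cl
Why: Standard phenol silylation; the bulky silyl ethers also block every ring position except C5 for the next step.

**Step 2**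
Reactants: 2 1,3-bis(tert-butyldimethylsilyloxy)benzene
Product: 3 3,5-bis(tert-butyldimethylsilyloxy)phenol
Conditions: [Ir(OMe)(cod)]2 (1 mol %), dtbpy (2 mol %), B2pin2 (0.7 equiv), hexane, 80 °C; evaporate; then Oxone, acetone/H2O, rt, 10 min
Reagents that add atoms: Oxone (oxygen atom), OOS(=O)(=O)[O-].[K+]
Why: One-pot Ir-catalysed C–H borylation/oxidation; borylation is sterically controlled and goes only to C5, the one C–H with no ortho substituent, and short Oxone exposure leaves aryl TBS ethers intact.

**Step 3**
Reactants: 3 3,5-bis(tert-butyldimethylsilyloxy)phenol; 4 formaldehyde (as paraformaldehyde)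
Product: 5 2-hydroxy-4,6-bis(tert-butyldimethylsilyloxy)benzaldehyde
Conditions: MgCl2, Et3N, (CH2O)n, MeCN, 75 °C
Reagents that add atoms: none (the formyl group comes from reactant 4)
Why: Mg-phenoxide-directed ortho-formylation (Casnati–Skattebøl); the two ortho positions are equivalent by symmetry and the para position is not reached by the chelated formaldehyde, so one regioisomer forms.

**Step 4**
Reactants: 6 catechol (3 equiv); 7 3-chloro-3-methylbut-1-yne
Product: 8 2,2-dimethyl-2H-chromen-8-ol
Conditions: K2CO3, KI, CuI (5 mol %), DMF, 60 °C, N2; then 150 °C in the same flask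
Reagents that add atoms: none
Why: Cu-assisted mono-O-propargylation followed by aryl propargyl ether Claisen rearrangement, 1,5-H shift and oxa-6π electrocyclisation; only the unsubstituted ortho carbon can rearomatise, which places the remaining OH at C8.

**Step 5**
Reactants: 8 2,2-dimethyl-2H-chromen-8-ol
Product: 9 tert-butyl[(2,2-dimethyl-2H-chromen-8-yl)oxy]dimethylsilane
Conditions: TBSCl, imidazole, DMF, rt
Reagents that add atoms: TBSCl, CC(C)(C)[Si](C)(C)Cl
Why: Standard phenol silylation; it removes the O–H before borylation and the radical step and adds no C–H bonds that are prone to hydrogen abstraction.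

**Step 6**
Reactants: 9 tert-butyl[(2,2-dimethyl-2H-chromen-8-yl)oxy]dimethylsilane; 10 vinyl bromide
Product: 11 tert-butyl[(6-ethenyl-2,2-dimethyl-2H-chromen-8-yl)oxy]dimethylsilane
Conditions: [Ir(OMe)(cod)]2 (1.5 mol %), dtbpy (3 mol %), B2pin2 (0.8 equiv), THF, 80 °C; then Pd(dppf)Cl2 (3 mol %), aq K3PO4, vinyl bromide (1 M in THF, 3 equiv), 50 °C, sealed tube
Reagents that add atoms: none (the vinyl group comes from reactant 10; boron is lost)
Why: One-pot C–H borylation/Suzuki–Miyaura coupling; C6–H is the only aromatic C–H without an ortho substituent (C5 is next to the ring fusion, C7 next to OTBS), and the hindered ring alkene C–H bonds react more slowly.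

**Step 7 (key step)**
Reactants: 5 2-hydroxy-4,6-bis(tert-butyldimethylsilyloxy)benzaldehyde (1.5 equiv); 11 tert-butyl[(6-ethenyl-2,2-dimethyl-2H-chromen-8-yl)oxy]dimethylsilane (1.0 equiv)
Product: 12 (2S)-5,7-bis(tert-butyldimethylsilyloxy)-2-[8-(tert-butyldimethylsilyloxy)-2,2-dimethyl-2H-chromen-6-yl]-2,3-dihydro-4H-chromen-4-one
Conditions: Cu(MeCN)4PF6 (10 mol %), t-Bu-Box (12 mol %; enantiomer chosen for the 2S configuration of 12), PhCO3t-Bu (1.3 equiv, slow addition), MeCN, 25 °C, N2
Reagents that add atoms: none
Why: Proposed new method: Cu(I) and the perester give Cu(II) and t-BuO•, which abstracts the formyl H of 5 (its OH is held in the O–H···O=C bond or as the Cu chelate); the nucleophilic aroyl radical adds to the terminal vinyl carbon of 11 (C3–C4), and the benzylic radical, whose phenoxide/ketone is chelated to the chiral Cu(II)–Box centre, is captured intramolecularly as a Cu(III) alkyl that reductively eliminates O1–C2, with the Box ligand differentiating the faces of the radical to give 2S (the sense of induction cannot be predicted for a new reaction, so it is checked by CD/chiral HPLC to settle the choice of ligand enantiomer); the closest known reactions are peroxide-initiated acyl-radical additions of aldehydes to styrenes, Cu/bisoxazoline enantioselective radical oxy-functionalisation of styrenes, and Kharasch–Sosnovsky C–O coupling.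

**Step 8**
Reactants: 12 tris-TBS flavanone
Product: 13 (2S)-5,7-dihydroxy-2-(8-hydroxy-2,2-dimethyl-2H-chromen-6-yl)-2,3-dihydro-4H-chromen-4-one (target)
Conditions: TBAF/AcOH (1:1, 3.5 equiv), THF, 0 °C
Reagents that add atoms: none
Why: Fluoride cleavage of the three aryl silyl ethers; the acetic acid buffer prevents base-induced retro-oxa-Michael opening, so C2 is not racemised, and the chromene is untouched.

## Compound list

1 | resorcinol | Oc1cccc(O)c1 | starting material
2 | 1,3-bis(tert-butyldimethylsilyloxy)benzene | CC(C)(C)[Si](C)(C)Oc1cccc(O[Si](C)(C)C(C)(C)C)c1 | intermediate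
3 | 3,5-bis(tert-butyldimethylsilyloxy)phenol | Oc1cc(O[Si](C)(C)C(C)(C)C)cc(O[Si](C)(C)C(C)(C)C)c1 | intermediate
4 | formaldehyde (paraformaldehyde) | C=O | starting material
5 | 2-hydroxy-4,6-bis(tert-butyldimethylsilyloxy)benzaldehyde | O=Cc1c(O)cc(O[Si](C)(C)C(C)(C)C)cc1O[Si](C)(C)C(C)(C)C | intermediate
6 | catechol | Oc1ccccc1O | starting material
7 | 3-chloro-3-methylbut-1-yne | C#CC(C)(C)Cl | starting material
8 | 2,2-dimethyl-2H-chromen-8-ol | CC1(C)C=Cc2cccc(O)c2O1 | intermediate
9 | tert-butyl[(2,2-dimethyl-2H-chromen-8-yl)oxy]dimethylsilane | CC1(C)C=Cc2cccc(O[Si](C)(C)C(C)(C)C)c2O1 | intermediate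
10 | vinyl bromide | C=CBr | starting material
11 | tert-butyl[(6-ethenyl-2,2-dimethyl-2H-chromen-8-yl)oxy]dimethylsilane | C=Cc1cc2C=CC(C)(C)Oc2c(O[Si](C)(C)C(C)(C)C)c1 | intermediate
12 | (2S)-5,7-bis(TBSO)-2-[8-(TBSO)-2,2-dimethyl-2H-chromen-6-yl]chroman-4-one | CC1(C)C=Cc2cc([C@@H]3CC(=O)c4c(O[Si](C)(C)C(C)(C)C)cc(O[Si](C)(C)C(C)(C)C)cc4O3)cc(O[Si](C)(C)C(C)(C)C)c2O1 | intermediate
13 | (2S)-5,7-dihydroxy-2-(8-hydroxy-2,2-dimethyl-2H-chromen-6-yl)-2,3-dihydro-4H-chromen-4-one | CC1(C)C=Cc2cc([C@@H]3CC(=O)c4c(O)cc(O)cc4O3)cc(O)c2O1 | target

## Summary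

Total steps: 8 (step 4 is run as a one-flask alkylation/rearrangement and steps 2 and 6 as one-pot borylation sequences).
Longest linear sequence: 5 steps (1→2→3→5→12→13, or 6→8→9→11→12→13).

Three steps most likely to fail:

1. **Step 7.** Risks are phenol or product C2–H abstraction by t-BuO•, β-H loss to the 2'-hydroxychalcone, over-oxidation to the flavone, and a racemic pathway through the p-alkoxybenzyl cation. Fallback: keep the radical C–C bond formation but run it as a Cu/peroxide oxidative acylation of 11 with 5 to the 2'-hydroxychalcone, desilylate, and set C2 in a separate enantioselective oxa-Michael ring closure (chalcone isomerase or a chiral bifunctional thiourea).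
2. **Step 6.** Risks are Ir-mediated borylation or hydroboration at the chromene alkene and partial TBS loss under aqueous base. Fallback: carry the benzylic carbon from the start, i.e. formylate catechol to 3,4-dihydroxybenzaldehyde, do the 4-O-selective propargylation/Claisen to 8-hydroxy-2,2-dimethylchromene-6-carbaldehyde, silylate, and methylenate (Wittig) to 11.
3. **Step 4.** Risks are bis-alkylation and a low-yielding thermal cascade with the free ortho-OH. Fallback: build the pyran ring by condensing catechol with 3-methylbut-2-enal (Ti(OEt)4- or amine-mediated ortho-alkylation, o-quinone methide, oxa-6π) instead of the propargyl ether Claisen.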